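**Plan**

- Retrosynthesis: the two MOM ethers are removed last. Ring A (a1 carrying the quaternary carbon, a4 the hydroxyl, a5 the diaryl-ether oxygen) is the dehydrogenated form of a 4-alkyl-6-aryloxycyclohex-2-enone, so no aryl–oxygen coupling is required.
- That cyclohexenone is cut at a1–a6 and a2–a3 into an S β-quaternary aldehyde (a1, a2) and a 3-aryloxybut-3-en-2-one (a3–a6) whose aryloxy group is ring B with its own arm.
- Ring B: the aryl–quaternary-carbon bond is cut by SN2′ arylation of farnesyl phosphate. Aldehyde: the quaternary C–B bond is cut by SN2′ borylation of farnesyl carbonate, followed by two one-carbon boron homologations.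
- Forward: farnesol gives the aldehyde in 4 steps. The ring B bromide is arylated, O-alkylated with a chlorodiketone and methylenated to the aryloxy enone. Both halves are joined and ring A is closed in one enamine Michael–aldol operation, ring A is aromatised, and the MOM groups are removed.
- Stereochemistry: both quaternary centres come from chiral carbene–copper catalysis on (E)-farnesyl electrophiles, with boron and aryl delivered to opposite faces. The S boronate leads to the S aldehyde and the R arm on ring A; the arylation gives the S arm on ring B. Neither centre has an α-hydrogen, and the two ring stereocentres made in the annulation disappear on aromatisation.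

Key step: step 13

Remark: (2E,6E)-farnesol, 5-bromo-2,3-dihydroxybenzaldehyde and 3-chloropentane-2,4-dione are taken as purchasable. Both antipodes of the chiral imidazolinium salts are taken as accessible, and in steps 2 and 9 the antipode is chosen that gives the stated configuration. Descriptor changes along the aldehyde branch (S, R, S, R) reflect changes in substituent priority, not inversion.

**Step 1**
Reactants: 1 (2E,6E)-farnesol
Product: 2 methyl (2E,6E)-3,7,11-trimethyldodeca-2,6,10-trien-1-yl carbonate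
Conditions: ClCO2Me, pyridine, CH2Cl2, 0 °C → rt
Reagents that add atoms: methyl chloroformate, COC(=O)Cl
Why: Acylation of the primary allylic alcohol with a chloroformate gives the carbonate leaving group needed for the copper-catalysed allylic substitution; no stereocentre is involved.

**Step 2**
Reactants: 2 methyl farnesyl carbonate
Product: 3 4,4,5,5-tetramethyl-2-[(3S,6E)-3,7,11-trimethyldodeca-1,6,10-trien-3-yl]-1,3,2-dioxaborolane
Conditions: B2pin2, Cu(OTf)2 (5 mol %), chiral imidazolinium salt (5 mol %), NaOMe (cat.), DME, −30 °C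
Reagents that add atoms: bis(pinacolato)diboron, CC1(C)OB(OC1(C)C)B1OC(C)(C)C(C)(C)O1
Why: In this copper-catalysed enantioselective allylic boryl substitution (SN2′), the carbene–Cu–B(pin) species places boron on C3 and expels methyl carbonate; the chiral carbene distinguishes the faces of the E alkene and sets the boron-bearing quaternary centre as S.

**Step 3**
Reactants: 3 tertiary allylic boronic ester
Product: 4 2-[(2R,5E)-2-ethenyl-2,6,10-trimethylundeca-5,9-dien-1-yl]-4,4,5,5-tetramethyl-1,3,2-dioxaborolane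
Conditions: BrCH2Cl, n-BuLi, THF, −78 °C → rt
Reagents that add atoms: bromochloromethane, ClCBr
Why: In this Matteson homologation, chloromethyllithium adds to boron and the tertiary allyl group undergoes 1,2-migration with loss of chloride and retention at the migrating carbon, so the quaternary centre is carried unchanged into a non-allylic primary boronic ester.

**Step 4**
Reactants: 4 homologated boronic ester
Product: 6 (3S,6E)-3-ethenyl-3,7,11-trimethyldodeca-6,10-dienal, via α-chloro boronic ester 5 (not isolated)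
Conditions: CH2Cl2, n-BuLi, THF, −100 °C; ZnCl2, −100 °C → rt; then H2O2, aq. NaHCO3, THF, 0 °C
Reagents that add atoms: dichloromethane, ClCCl; hydrogen peroxide, OO
Why: A second Matteson homologation with dichloromethyllithium (ZnCl2-assisted 1,2-shift of the primary alkyl group) gives the α-chloro boronic ester, and buffered peroxide oxidation gives the α-chloro alcohol, which loses HCl to the aldehyde; the quaternary centre is untouched.

**Step 5**
Reactants: 1 (2E,6E)-farnesol
Product: 7 diethyl (2E,6E)-3,7,11-trimethyldodeca-2,6,10-trien-1-yl phosphate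
Conditions: ClP(O)(OEt)2, Et3N, DMAP (cat.), CH2Cl2, 0 °C
Reagents that add atoms: diethyl chlorophosphate, CCOP(=O)(Cl)OCC
Why: Phosphorylation of the allylic alcohol gives the leaving group that favours SN2′ over SN2 in copper-catalysed allylic substitution.

**Step 6**
Reactants: 8 5-bromo-2,3-dihydroxybenzaldehyde
Product: 9 5-bromo-2,3-bis(methoxymethoxy)benzaldehyde
Conditions: MOMCl, i-Pr2NEt, DMAP (cat.), CH2Cl2, 0 → 40 °C
Reagents that add atoms: chloromethyl methyl ether, COCCl
Why: O-alkylation of both phenols (MOM protection) masks the future b4 and b5 hydroxyls with groups that survive organolithium, base and amine conditions.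

**Step 7**
Reactants: 9 bis-MOM benzaldehyde
Product: 11 5-bromo-2,3-bis(methoxymethoxy)phenol, via aryl formate 10 (not isolated)
Conditions: mCPBA, CH2Cl2, 0 °C → rt; then K2CO3 (cat.), MeOH, rt
Reagents that add atoms: 3-chloroperoxybenzoic acid, OOC(=O)c1cccc(Cl)c1
Why: In this Baeyer–Villiger (Dakin-type) oxidation the electron-rich aryl group migrates in preference to hydrogen, and methanolysis of the formate frees only the oxygen that will become the diaryl-ether oxygen.

**Step 8**
Reactants: 11 5-bromo-2,3-bis(methoxymethoxy)phenol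
Product: 12 [5-bromo-2,3-bis(methoxymethoxy)phenoxy](tert-butyl)dimethylsilane
Conditions: TBSCl, imidazole, DMF, rt
Reagents that add atoms: tert-butyldimethylsilyl chloride, CC(C)(C)[Si](C)(C)Cl
Why: Silylation removes the acidic phenol proton before the organolithium step and can later be reversed with fluoride without touching the MOM ethers.

**Step 9**
Reactants: 12 aryl bromide; 7 diethyl farnesyl phosphate
Product: 15 tert-butyl{2,3-bis(methoxymethoxy)-5-[(3S,6E)-3,7,11-trimethyldodeca-1,6,10-trien-3-yl]phenoxy}dimethylsilane, via aryllithium 13 (not isolated), via aryl(diethyl)aluminium 14 (not isolated)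
Conditions: t-BuLi (2 equiv), Et2O, −78 °C; Et2AlCl, −78 °C → rt; then 7, CuCl2·2H2O (cat.), chiral sulfonate-bearing imidazolinium salt (cat.), THF, −30 °C
Reagents that add atoms: none
Why: After bromine–lithium exchange and transmetalation, this copper-catalysed enantioselective allylic substitution (SN2′) transfers aryl in preference to ethyl to the γ-carbon of the phosphate; the chiral carbene on copper selects the alkene face and sets the aryl-bearing quaternary centre as S.

**Step 10**
Reactants: 15 silyl ether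
Product: 16 2,3-bis(methoxymethoxy)-5-[(3S,6E)-3,7,11-trimethyldodeca-1,6,10-trien-3-yl]phenol
Conditions: TBAF, AcOH, THF, 0 °C
Reagents that add atoms: none
Why: Fluoride cleaves the aryl silyl ether selectively (desilylation), and acetic acid buffers the phenoxide; MOM ethers and alkenes are inert.

**Step 11**
Reactants: 16 ring B phenol; 17 3-chloropentane-2,4-dione
Product: 18 3-{2,3-bis(methoxymethoxy)-5-[(3S,6E)-3,7,11-trimethyldodeca-1,6,10-trien-3-yl]phenoxy}pentane-2,4-dione
Conditions: K2CO3, acetone, reflux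
Reagents that add atoms: none
Why: In this Williamson ether synthesis the phenoxide displaces chloride from the α-chloro-1,3-diketone, installing the ether oxygen together with carbons a3, a4 and a5 of the future ring A.

**Step 12**
Reactants: 18 aryloxy diketone
Product: 19 3-{2,3-bis(methoxymethoxy)-5-[(3S,6E)-3,7,11-trimethyldodeca-1,6,10-trien-3-yl]phenoxy}but-3-en-2-one
Conditions: 37 % aq. CH2O, K2CO3, THF–H2O, 0 °C → rt
Reagents that add atoms: formaldehyde, C=O
Why: In this deacetylative methylenation the diketone enolate adds to formaldehyde, the now non-enolisable hydroxymethyl diketone undergoes retro-Claisen acetyl transfer, and E1cB loss of acetate places the methylene unambiguously on the oxygen-bearing carbon.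

**Step 13**
Reactants: 6 (3S,6E)-3-ethenyl-3,7,11-trimethyldodeca-6,10-dienal; 19 aryloxy enone
Product: 22 6-{2,3-bis(methoxymethoxy)-5-[(3S,6E)-3,7,11-trimethyldodeca-1,6,10-trien-3-yl]phenoxy}-4-[(3R,6E)-3,7,11-trimethyldodeca-1,6,10-trien-3-yl]cyclohex-2-en-1-one (ring centres C4 and C6 unassigned), via pyrrolidine enamine 20 (not isolated), via ketoaldehyde 21 (not isolated)
Conditions: pyrrolidine (1.05 equiv), 4 Å MS, PhMe, rt; 19, rt → 60 °C; then AcOH–NaOAc–H2O, 60 °C
Reagents that add atoms: none
Why: Pyrrolidine converts 6 into its E enamine, whose β-carbon (future a1) adds to the unsubstituted terminus of enone 19 (future a6); hydrolysis gives ketoaldehyde 21, whose methyl ketone (a3) then adds to the aldehyde carbon (a2) under pyrrolidinium acetate catalysis and loses water. The closest known reaction is the Stork enamine variant of the Robinson annulation of aldehydes with vinyl ketones to 4-substituted cyclohex-2-enones, including vinyl ketones that carry an α-heteroatom. Ring A closes by a 6-(enolexo)-exo-trig aldol addition followed by E1cB dehydration, since the other enolisable positions (the aryloxy-bearing CH and the aldehyde α-CH) could only form four-membered rings. The new stereocentres C4 and C6 are formed without control and need none, because both become sp2 in step 14, while the two quaternary centres have no α-hydrogen and cannot epimerise. The step needs C-alkylation at the enone terminus and the para relationship of a1 and a4, and both follow from the enone itself, whose only electrophilic carbon is the CH2 and whose carbonyl and aryloxy carbons become a4 and a5.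

**Step 14**
Reactants: 22 cyclohexenone
Product: 25 2-{2,3-bis(methoxymethoxy)-5-[(3S,6E)-3,7,11-trimethyldodeca-1,6,10-trien-3-yl]phenoxy}-4-[(3R,6E)-3,7,11-trimethyldodeca-1,6,10-trien-3-yl]phenol, via silyl dienol ether 23 (not isolated), via cyclohexadienone 24 (not isolated)
Conditions: LiN(i-Pr)2 (LDA), THF, −78 °C; TMSCl, −78 → 0 °C; then Pd(OAc)2 (1.1 equiv), MeCN, rt
Reagents that add atoms: none
Why: In this Saegusa–Ito oxidation, kinetic deprotonation at C6 and silylation give the cross-conjugated silyl dienol ether, Pd(OAc)2 forms the palladium enolate and β-hydride elimination introduces C5=C6; the resulting 4H-dienone tautomerises to the phenol, removing both ring stereocentres.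

**Step 15**
Reactants: 25 bis-MOM diaryl ether
Product: 26 3-{2-hydroxy-5-[(3R,6E)-3,7,11-trimethyldodeca-1,6,10-trien-3-yl]phenoxy}-5-[(3S,6E)-3,7,11-trimethyldodeca-1,6,10-trien-3-yl]benzene-1,2-diol
Conditions: TMSOTf, 2,2′-bipyridyl, MeCN, 0 °C → rt; then H2O
Reagents that add atoms: none
Why: The silyl triflate–bipyridyl pair converts each aryl MOM ether into an aryl silyl ether that hydrolyses on aqueous work-up (MOM ether cleavage), so the trisubstituted alkenes and allylic quaternary centres never meet a free strong acid.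

**Compound list**

1 | (2E,6E)-farnesol | CC(C)=CCC/C(C)=C/CC/C(C)=C/CO | starting material
2 | methyl (2E,6E)-3,7,11-trimethyldodeca-2,6,10-trien-1-yl carbonate | CC(C)=CCC/C(C)=C/CC/C(C)=C/COC(=O)OC | intermediate
3 | 4,4,5,5-tetramethyl-2-[(3S,6E)-3,7,11-trimethyldodeca-1,6,10-trien-3-yl]-1,3,2-dioxaborolane | CC1(C)OB(OC1(C)C)[C@@](C)(C=C)CC/C=C(\C)CCC=C(C)C | intermediate
4 | 2-[(2R,5E)-2-ethenyl-2,6,10-trimethylundeca-5,9-dien-1-yl]-4,4,5,5-tetramethyl-1,3,2-dioxaborolane | CC1(C)OB(OC1(C)C)C[C@@](C)(C=C)CC/C=C(\C)CCC=C(C)C | intermediate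
5 | 2-[(3S,6E)-1-chloro-3-ethenyl-3,7,11-trimethyldodeca-6,10-dien-1-yl]-4,4,5,5-tetramethyl-1,3,2-dioxaborolane (C1 epimers) | CC1(C)OB(OC1(C)C)C(Cl)C[C@@](C)(C=C)CC/C=C(\C)CCC=C(C)C | intermediate
6 | (3S,6E)-3-ethenyl-3,7,11-trimethyldodeca-6,10-dienal | O=CC[C@@](C)(C=C)CC/C=C(\C)CCC=C(C)C | intermediate
7 | diethyl (2E,6E)-3,7,11-trimethyldodeca-2,6,10-trien-1-yl phosphate | CC(C)=CCC/C(C)=C/CC/C(C)=C/COP(=O)(OCC)OCC | intermediate
8 | 5-bromo-2,3-dihydroxybenzaldehyde | O=Cc1cc(Br)cc(O)c1O | starting material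
9 | 5-bromo-2,3-bis(methoxymethoxy)benzaldehyde | O=Cc1cc(Br)cc(OCOC)c1OCOC | intermediate
10 | 5-bromo-2,3-bis(methoxymethoxy)phenyl formate | O=COc1cc(Br)cc(OCOC)c1OCOC | intermediate
11 | 5-bromo-2,3-bis(methoxymethoxy)phenol | Oc1cc(Br)cc(OCOC)c1OCOC | intermediate
12 | [5-bromo-2,3-bis(methoxymethoxy)phenoxy](tert-butyl)dimethylsilane | CC(C)(C)[Si](C)(C)Oc1cc(Br)cc(OCOC)c1OCOC | intermediate
13 | {3-[(tert-butyldimethylsilyl)oxy]-4,5-bis(methoxymethoxy)phenyl}lithium | [Li]c1cc(O[Si](C)(C)C(C)(C)C)c(OCOC)c(OCOC)c1 | intermediate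
14 | {3-[(tert-butyldimethylsilyl)oxy]-4,5-bis(methoxymethoxy)phenyl}diethylaluminium | CC[Al](CC)c1cc(O[Si](C)(C)C(C)(C)C)c(OCOC)c(OCOC)c1 | intermediate
15 | tert-butyl{2,3-bis(methoxymethoxy)-5-[(3S,6E)-3,7,11-trimethyldodeca-1,6,10-trien-3-yl]phenoxy}dimethylsilane | CC(C)(C)[Si](C)(C)Oc1cc([C@](C)(C=C)CC/C=C(\C)CCC=C(C)C)cc(OCOC)c1OCOC | intermediate
16 | 2,3-bis(methoxymethoxy)-5-[(3S,6E)-3,7,11-trimethyldodeca-1,6,10-trien-3-yl]phenol | Oc1cc([C@](C)(C=C)CC/C=C(\C)CCC=C(C)C)cc(OCOC)c1OCOC | intermediate
17 | 3-chloropentane-2,4-dione | CC(=O)C(Cl)C(C)=O | starting material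
18 | 3-{2,3-bis(methoxymethoxy)-5-[(3S,6E)-3,7,11-trimethyldodeca-1,6,10-trien-3-yl]phenoxy}pentane-2,4-dione | CC(=O)C(Oc1cc([C@](C)(C=C)CC/C=C(\C)CCC=C(C)C)cc(OCOC)c1OCOC)C(C)=O | intermediate
19 | 3-{2,3-bis(methoxymethoxy)-5-[(3S,6E)-3,7,11-trimethyldodeca-1,6,10-trien-3-yl]phenoxy}but-3-en-2-one | C=C(Oc1cc([C@](C)(C=C)CC/C=C(\C)CCC=C(C)C)cc(OCOC)c1OCOC)C(C)=O | intermediate
20 | 1-[(1E,6E)-3-ethenyl-3,7,11-trimethyldodeca-1,6,10-trien-1-yl]pyrrolidine (E enamine of 6, quaternary centre as in 6) | N1(CCCC1)/C=C/[C@@](C)(C=C)CC/C=C(\C)CCC=C(C)C | intermediate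
21 | 4-{2,3-bis(methoxymethoxy)-5-[(3S,6E)-3,7,11-trimethyldodeca-1,6,10-trien-3-yl]phenoxy}-5-oxo-2-[(3R,6E)-3,7,11-trimethyldodeca-1,6,10-trien-3-yl]hexanal (C2 and C4 unassigned) | O=CC(CC(Oc1cc([C@](C)(C=C)CC/C=C(\C)CCC=C(C)C)cc(OCOC)c1OCOC)C(C)=O)[C@@](C)(C=C)CC/C=C(\C)CCC=C(C)C | intermediate
22 | 6-{2,3-bis(methoxymethoxy)-5-[(3S,6E)-3,7,11-trimethyldodeca-1,6,10-trien-3-yl]phenoxy}-4-[(3R,6E)-3,7,11-trimethyldodeca-1,6,10-trien-3-yl]cyclohex-2-en-1-one (C4 and C6 unassigned) | O=C1C=CC([C@@](C)(C=C)CC/C=C(\C)CCC=C(C)C)CC1Oc1cc([C@](C)(C=C)CC/C=C(\C)CCC=C(C)C)cc(OCOC)c1OCOC | intermediate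
23 | trimethyl{[2-aryloxy-4-alkylcyclohexa-1,5-dien-1-yl]oxy}silane, aryloxy and alkyl groups as in 22 (C4 unassigned) | C[Si](C)(C)OC1=C(Oc2cc([C@](C)(C=C)CC/C=C(\C)CCC=C(C)C)cc(OCOC)c2OCOC)CC([C@@](C)(C=C)CC/C=C(\C)CCC=C(C)C)C=C1 | intermediate
24 | 2-aryloxy-4-alkylcyclohexa-2,5-dien-1-one, aryloxy and alkyl groups as in 22 (C4 unassigned) | O=C1C=CC([C@@](C)(C=C)CC/C=C(\C)CCC=C(C)C)C=C1Oc1cc([C@](C)(C=C)CC/C=C(\C)CCC=C(C)C)cc(OCOC)c1OCOC | intermediate
25 | 2-{2,3-bis(methoxymethoxy)-5-[(3S,6E)-3,7,11-trimethyldodeca-1,6,10-trien-3-yl]phenoxy}-4-[(3R,6E)-3,7,11-trimethyldodeca-1,6,10-trien-3-yl]phenol | C=C[C@@](C)(CC/C=C(\C)CCC=C(C)C)c1ccc(O)c(Oc2cc([C@](C)(C=C)CC/C=C(\C)CCC=C(C)C)cc(OCOC)c2OCOC)c1 | intermediate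
26 | 3-{2-hydroxy-5-[(3R,6E)-3,7,11-trimethyldodeca-1,6,10-trien-3-yl]phenoxy}-5-[(3S,6E)-3,7,11-trimethyldodeca-1,6,10-trien-3-yl]benzene-1,2-diol | C=C[C@@](C)(CC/C=C(\C)CCC=C(C)C)c1ccc(O)c(Oc2cc([C@](C)(C=C)CC/C=C(\C)CCC=C(C)C)cc(O)c2O)c1 | target

**Step count and risks**

Total: 15 steps. Longest linear sequence: 10 steps (steps 6 to 15, from 8).

**Step 13.** The hindered enamine, whose nucleophilic carbon sits next to a quaternary centre, may add too slowly to the α-branched, oxygen-donor-substituted enone, so that enone polymerisation or reversible N-alkylation takes over. The fallback sets out from aldehyde 6 and phenol 16 and returns at cyclohexenone 22. Aldehyde 6 would be annulated with methyl vinyl ketone under the same enamine protocol to give 4-[(3R,6E)-3,7,11-trimethyldodeca-1,6,10-trien-3-yl]cyclohex-2-en-1-one F1. Kinetic enolisation and silylation (LiN(i-Pr)2, TMSCl, THF, −78 °C) would give its trimethylsilyl dienol ether F2, and N-bromosuccinimide at −78 °C would give the 6-bromo enone F3. Displacement of bromide by the phenoxide of 16 (K2CO3, acetone, rt) would then give 22; here the ether bond is made by substitution on the ring instead of being carried in by the enone.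

**Step 3.** Ate-complex formation at the crowded tertiary allylic boron may be slow, and 1,3-borotropic shift to the linear farnesyl boronate may compete before the 1,2-migration. The fallback sets out from phosphate 7 and returns at aldehyde 6. Copper-catalysed enantioselective SN2′ substitution of 7 with diisobutyl[(trimethylsilyl)ethynyl]aluminium (from trimethylsilylacetylene and i-Bu2AlH with catalytic Et3N; CuCl2·2H2O and the suitable antipode of the sulfonate-bearing imidazolinium salt, THF, −30 °C) would give trimethyl[(3R,6E)-3-ethenyl-3,7,11-trimethyldodeca-6,10-dien-1-yn-1-yl]silane F4. K2CO3 in MeOH would give the terminal alkyne (3R,6E)-3-ethenyl-3,7,11-trimethyldodeca-6,10-dien-1-yne F5. Alkyne-selective copper-catalysed protoboration (B2pin2, CuCl, NaOt-Bu, Xantphos, MeOH, THF) would give the E alkenyl boronic ester F6, and oxidation with NaBO3·4H2O would give 6.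

**Step 12.** Retro-Claisen deacetylation may occur before hydroxymethylation, or hydroxide and enolates may add to the newly formed enone in the aqueous base. The fallback sets out from phenol 16 and returns at enone 19. Alkylation of 16 with chloroacetone (K2CO3, acetone) would give 1-aryloxypropan-2-one F7. Dimethylmethylideneammonium iodide in MeCN would react at the oxygen-bearing α-carbon, the position at which α-oxygenated acetones enolise preferentially, to give the Mannich base 3-aryloxy-4-(dimethylamino)butan-2-one F8. N-methylation with MeI and elimination with NaHCO3 would give 19.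

**Further compounds**

F1 | step 13 | 4-[(3R,6E)-3,7,11-trimethyldodeca-1,6,10-trien-3-yl]cyclohex-2-en-1-one (C4 unassigned) | O=C1C=CC([C@@](C)(C=C)CC/C=C(\C)CCC=C(C)C)CC1
F2 | step 13 | trimethyl({4-[(3R,6E)-3,7,11-trimethyldodeca-1,6,10-trien-3-yl]cyclohexa-1,5-dien-1-yl}oxy)silane | C[Si](C)(C)OC1=CCC([C@@](C)(C=C)CC/C=C(\C)CCC=C(C)C)C=C1
F3 | step 13 | 6-bromo-4-[(3R,6E)-3,7,11-trimethyldodeca-1,6,10-trien-3-yl]cyclohex-2-en-1-one (C4 and C6 unassigned) | O=C1C=CC([C@@](C)(C=C)CC/C=C(\C)CCC=C(C)C)CC1Br
F4 | step 3 | trimethyl[(3R,6E)-3-ethenyl-3,7,11-trimethyldodeca-6,10-dien-1-yn-1-yl]silane | C[Si](C)(C)C#C[C@@](C)(C=C)CC/C=C(\C)CCC=C(C)C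
F5 | step 3 | (3R,6E)-3-ethenyl-3,7,11-trimethyldodeca-6,10-dien-1-yne | C#C[C@@](C)(C=C)CC/C=C(\C)CCC=C(C)C
F6 | step 3 | 2-[(1E,6E)-3-ethenyl-3,7,11-trimethyldodeca-1,6,10-trien-1-yl]-4,4,5,5-tetramethyl-1,3,2-dioxaborolane (quaternary centre as in 6) | CC1(C)OB(/C=C/[C@@](C)(C=C)CC/C=C(\C)CCC=C(C)C)OC1(C)C
F7 | step 12 | 1-{2,3-bis(methoxymethoxy)-5-[(3S,6E)-3,7,11-trimethyldodeca-1,6,10-trien-3-yl]phenoxy}propan-2-one | CC(=O)COc1cc([C@](C)(C=C)CC/C=C(\C)CCC=C(C)C)cc(OCOC)c1OCOC
F8 | step 12 | 3-{2,3-bis(methoxymethoxy)-5-[(3S,6E)-3,7,11-trimethyldodeca-1,6,10-trien-3-yl]phenoxy}-4-(dimethylamino)butan-2-one (C3 unassigned) | CC(=O)C(CN(C)C)Oc1cc([C@](C)(C=C)CC/C=C(\C)CCC=C(C)C)cc(OCOC)c1OCOC
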